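## Retrosynthetic overview
1. Ring order is oxolane first, macrolactone second, oxirane last. The oxirane comes from a final Shi epoxidation of the distal C22=C23 alkene of a sorbyl-type side chain.
2. Macrolactone: C7–C8 is closed by a Sonogashira reaction, followed by alkyne-to-8Z reduction. C2=C3 comes from a Still–Gennari olefination between a C19 phosphonopropanoate and aldehyde fragment C (C3–C7). The C5 ketone is unmasked late to protect C4.
3. C19–C20: Felkin-selective Nozaki–Hiyama–Kishi addition of a dienyl iodide to the C19 aldehyde.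
4. Oxolane: Nozaki–Hiyama–Kishi union at C13–C14 of Z-vinyl iodide fragment B (C8–C13) with α-methoxy aldehyde fragment A (C14–C20). O14 then displaces a C17 mesylate with inversion.
5. Sources: A from (S)-α-hydroxy-γ-butyrolactone and a Brown Z-crotylboration. B and C both start from propargyl alcohol (anti-carbomagnesiation versus syn-carboalumination) and use a phosphoric-acid-catalysed propargylation and a Crimmins aldol.

Assumption: carbons are numbered C1 (lactone C=O) to C24 (oxirane methyl) along the chain, and 5, 8, 25, 31, (+)-Ipc2BOMe, (R)-TRIP and the D-fructose-derived Shi ketone are taken as catalogue compounds.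

## Route

### Fragment B (C8–C13)

Step 1
Reactants: 1 prop-2-yn-1-ol
Product: 3 (Z)-3-iodo-2-methylprop-2-en-1-ol, via vinylmagnesium alkoxide 2 (not isolated)
Conditions: MeMgBr (3 equiv), copper iodide (CuI, 10 mol %), THF, 0 °C to rt; then I2, -78 to 0 °C; aq work-up
Reagents that add atoms: methylmagnesium bromide C[Mg]Br; iodine [I][I]
Why: Copper-catalysed anti-carbomagnesiation of the propargylic alkoxide puts methyl on C12 and holds the vinylmagnesium cis to CH2O by chelation, and iodinolysis with retention fixes the geometry that becomes 12Z.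

Step 2
Reactants: 3 (Z)-3-iodo-2-methylprop-2-en-1-ol
Product: 4 (Z)-3-iodo-2-methylprop-2-enal
Conditions: MnO2, CH2Cl2, rt, dark
Reagents that add atoms: none
Why: Allylic alcohol oxidation on MnO2 is neutral, so the vinyl iodide and the Z geometry survive.

Step 3
Reactants: 4 (Z)-3-iodo-2-methylprop-2-enal; 5 allenylboronic acid pinacol ester
Product: 6 (1Z,3R)-1-iodo-2-methylhex-1-en-5-yn-3-ol
Conditions: (R)-TRIP [(R)-3,3'-bis(2,4,6-triisopropylphenyl)BINOL hydrogen phosphate, 5 mol %], 4 Å MS, toluene, -20 °C; aq work-up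
Reagents that add atoms: none
Why: Chiral phosphoric acid-catalysed allenylboration (asymmetric propargylation) runs through a closed six-membered SE2' transition state in which the (R)-acid directs attack to the Re face of the conjugated aldehyde and sets C11 as R.

Step 4
Reactants: 6 (1Z,3R)-1-iodo-2-methylhex-1-en-5-yn-3-ol
Product: 7 fragment B, tert-butyl{[(1Z,3R)-1-iodo-2-methylhex-1-en-5-yn-3-yl]oxy}dimethylsilane
Conditions: TBSCl, imidazole, DMF, rt
Reagents that add atoms: tert-butyldimethylsilyl chloride CC(C)(C)[Si](C)(C)Cl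
Why: Standard silylation masks the C11 hydroxyl so that C19-OH is later the only acylation site, and C11 is not touched.

### Fragment A (C14–C20)

Step 5
Reactants: 8 (3S)-3-hydroxyoxolan-2-one
Product: 9 (3S)-3-methoxyoxolan-2-one
Conditions: MeI, Ag2O, MeCN, rt, dark
Reagents that add atoms: iodomethane C[I]
Why: Purdie methylation works without a strong base, so the chiral-pool centre (C15, S) is carried over without racemisation or ring opening.

Step 6
Reactants: 9 (3S)-3-methoxyoxolan-2-one
Product: 10 (2S)-4-hydroxy-N,2-dimethoxy-N-methylbutanamide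
Conditions: MeNH(OMe)·HCl, AlMe3, CH2Cl2, 0 °C to rt
Reagents that add atoms: N,O-dimethylhydroxylamine hydrochloride CNOC.Cl
Why: Weinreb aminolysis of the lactone with the aluminium amide frees the C17 primary alcohol and turns C14 into a latent aldehyde.

Step 7
Reactants: 10 (2S)-4-hydroxy-N,2-dimethoxy-N-methylbutanamide
Product: 11 (2S)-N,2-dimethoxy-N-methyl-4-oxobutanamide
Conditions: DMP, CH2Cl2, 0 °C to rt; used at once
Reagents that add atoms: none
Why: Dess–Martin oxidation is fast and base-free, so the β-methoxy aldehyde does not eliminate methanol and 10 has no time to relactonise.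

Step 8
Reactants: 11 (2S)-N,2-dimethoxy-N-methyl-4-oxobutanamide; 12 cis-but-2-ene
Product: 15 (2S,4S,5S)-4-hydroxy-N,2-dimethoxy-N,5-dimethylhept-6-enamide, via (Z)-crotylpotassium 13 (not isolated), via (Z)-crotyldiisopinocampheylborane 14 (not isolated)
Conditions: 12, n-BuLi, KOt-Bu, THF, -78 to -45 °C; (+)-Ipc2BOMe, -78 °C; BF3·OEt2; 11, -78 °C; ethanolamine work-up
Reagents that add atoms: none
Why: In the Brown asymmetric crotylboration the closed chair transition state turns the Z-crotyl geometry into the 17,18-syn relationship, and the (+)-Ipc groups choose the aldehyde face, which sets C18 (final configuration) and C17 (S, to be inverted in step 12).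

Step 9
Reactants: 15 (2S,4S,5S)-4-hydroxy-N,2-dimethoxy-N,5-dimethylhept-6-enamide
Product: 16 (2S,4S,5S)-N,2-dimethoxy-N,5-dimethyl-4-(methylsulfonyloxy)hept-6-enamide
Conditions: MsCl, Et3N, CH2Cl2, 0 °C; used at once
Reagents that add atoms: methanesulfonyl chloride CS(=O)(=O)Cl
Why: Mesylation with retention turns O17 into the leaving group and at the same time blocks lactonisation onto the amide.

Step 10
Reactants: 16 (2S,4S,5S)-N,2-dimethoxy-N,5-dimethyl-4-(methylsulfonyloxy)hept-6-enamide
Product: 17 fragment A, (3S,4S,6S)-6-methoxy-3-methyl-7-oxohept-1-en-4-yl methanesulfonate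
Conditions: DIBAL-H, CH2Cl2, -78 °C; aq work-up
Reagents that add atoms: none
Why: Reduction of the Weinreb amide stops at the chelated tetrahedral adduct, so the α-methoxy aldehyde appears only on work-up, and the mesylate and alkene are inert.

### Union of A and B, oxolane ring, side chain

Step 11
Reactants: 17 fragment A; 7 fragment B
Product: 18 (3S,4S,6S,7R,8Z,10R)-10-(tert-butyldimethylsilyloxy)-7-hydroxy-6-methoxy-3,9-dimethyltrideca-1,8-dien-12-yn-4-yl methanesulfonate
Conditions: CrCl2 (4 equiv), NiCl2 (1 mol %), DMSO, rt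
Reagents that add atoms: none
Why: In the Nozaki–Hiyama–Kishi coupling the alkenylchromium forms from 7 with retention of the Z geometry and adds only to the aldehyde, and the non-chelating polar Felkin–Anh (Cornforth) mode of the α-methoxy aldehyde gives the 14,15-anti alcohol (14R).

Step 12
Reactants: 18 open-chain C8–C20 hydroxy mesylate
Product: 19 tert-butyl{[(1Z,3R)-1-{(2R,3S,5R)-5-[(2S)-but-3-en-2-yl]-3-methoxyoxolan-2-yl}-2-methylhex-1-en-5-yn-3-yl]oxy}dimethylsilane
Conditions: KHMDS, THF, -78 to 0 °C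
Reagents that add atoms: none
Why: In the intramolecular Williamson etherification the C14 alkoxide displaces the C17 mesylate in a 5-exo-tet SN2 reaction with inversion (17S to 17R), which gives the 2,5-cis-oxolane with methoxy trans to both side chains.

Step 13
Reactants: 19 oxolane with but-3-en-2-yl group
Product: 21 (2R)-2-[(2R,4S,5R)-5-{(1Z,3R)-3-(tert-butyldimethylsilyloxy)-2-methylhex-1-en-5-yn-1-yl}-4-methoxyoxolan-2-yl]propanal, via vicinal diol 20 (not isolated)
Conditions: OsO4 (2 mol %), NaIO4, 2,6-lutidine, dioxane–H2O, rt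
Reagents that add atoms: sodium periodate [Na+].[O-]I(=O)(=O)=O
Why: In the Lemieux–Johnson cleavage OsO4 takes the unhindered monosubstituted alkene in preference to the C12=C13 alkene, which is shielded and deactivated by two allylic oxygens, and the buffered cleavage leaves C18 intact.

Step 14
Reactants: 22 (E)-but-2-enal
Product: 23 (1E,3E)-1-iodopenta-1,3-diene
Conditions: CHI3, CrCl2, THF, 0 °C
Reagents that add atoms: iodoform IC(I)I
Why: Takai olefination through the geminal dichromium species gives the E-vinyl iodide, and the existing E-alkene is untouched.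

Step 15
Reactants: 21 C19 aldehyde; 23 (1E,3E)-1-iodopenta-1,3-diene
Product: 24 (2S,3R,4E,6E)-2-[(2R,4S,5R)-5-{(1Z,3R)-3-(tert-butyldimethylsilyloxy)-2-methylhex-1-en-5-yn-1-yl}-4-methoxyoxolan-2-yl]octa-4,6-dien-3-ol
Conditions: CrCl2 (4 equiv), NiCl2 (1 mol %), DMSO–THF, rt
Reagents that add atoms: none
Why: In this Nozaki–Hiyama–Kishi coupling under neutral, non-chelating conditions, Felkin–Anh control by C18 and 1,3-anti induction by the C17 ring oxygen reinforce each other in the anti-configured aldehyde and set 19R with retention of the E,E-diene.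

Step 16
Reactants: 25 ethyl 2-[bis(2,2,2-trifluoroethoxy)phosphoryl]propanoate
Product: 26 2-[bis(2,2,2-trifluoroethoxy)phosphoryl]propanoic acid
Conditions: LiOH (1 equiv), THF–H2O, 0 °C; then HCl to pH 2
Reagents that add atoms: lithium hydroxide [Li+].[OH-]
Why: In this saponification the carboxylic ethyl ester, activated by the α-phosphoryl group, is cleaved at 0 °C before the phosphonate esters are attacked.

Step 17
Reactants: 24 C19 alcohol; 26 phosphonopropanoic acid
Product: 27 C19 2-[bis(2,2,2-trifluoroethoxy)phosphoryl]propanoate of 24 (11R,14R,15S,17R,18R,19R; epimers at the P-bearing carbon)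
Conditions: DCC, DMAP (cat.), CH2Cl2, 0 °C to rt
Reagents that add atoms: none
Why: Steglich esterification of the only free hydroxyl proceeds with retention at C19 and avoids ever activating an isomerisable Z-enoic acid.

### Fragment C (C3–C7)

Step 18
Reactants: 1 prop-2-yn-1-ol
Product: 29 (E)-3-iodo-2-methylprop-2-en-1-ol, via vinylalane 28 (not isolated)
Conditions: AlMe3, Cp2ZrCl2 (25 mol %), CH2Cl2, 0 °C to rt; then I2, THF, -30 °C; aq work-up
Reagents that add atoms: trimethylaluminium C[Al](C)C; iodine [I][I]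
Why: Negishi zirconium-catalysed syn-carboalumination adds methyl and terminal aluminium to the same face, and iodinolysis with retention gives the E-vinyl iodide that becomes 6E.

Step 19
Reactants: 29 (E)-3-iodo-2-methylprop-2-en-1-ol
Product: 30 (E)-3-iodo-2-methylprop-2-enal
Conditions: MnO2, CH2Cl2, rt
Reagents that add atoms: none
Why: Neutral allylic oxidation with MnO2 leaves the vinyl iodide and its geometry unchanged.

Step 20
Reactants: 30 (E)-3-iodo-2-methylprop-2-enal; 31 (4S)-4-benzyl-3-propanoyl-1,3-thiazolidine-2-thione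
Product: 33 (2R,3R,4E)-1-[(4S)-4-benzyl-2-sulfanylidene-1,3-thiazolidin-3-yl]-3-hydroxy-5-iodo-2,4-dimethylpent-4-en-1-one, via chlorotitanium enolate 32 (not isolated)
Conditions: TiCl4 (1.05 equiv), i-Pr2NEt (1.1 equiv), CH2Cl2, -78 °C; then 30, -78 °C
Reagents that add atoms: none
Why: In the Crimmins titanium aldol with one equivalent of base the thiocarbonyl stays bound to titanium, and the chelated Zimmerman–Traxler chair of the Z-enolate gives the non-Evans syn adduct, which sets C4 (the C5 carbinol is sacrificial).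

Step 21
Reactants: 33 syn-aldol adduct
Product: 34 C5 triethylsilyl ether of 33
Conditions: TESOTf, 2,6-lutidine, CH2Cl2, -78 to 0 °C
Reagents that add atoms: triethylsilyl trifluoromethanesulfonate CC[Si](CC)(CC)OS(=O)(=O)C(F)(F)F
Why: Silylation with the reactive triflate stops retro-aldol cleavage and installs a group that can later be removed beside the C11 TBS ether.

Step 22
Reactants: 34 silylated aldol adduct
Product: 35 fragment C, (2R,3R,4E)-5-iodo-2,4-dimethyl-3-(triethylsilyloxy)pent-4-enal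
Conditions: DIBAL-H, CH2Cl2, -78 °C; aq work-up
Reagents that add atoms: none
Why: Direct reductive removal of the thiazolidinethione stops at the aldehyde because the tetrahedral aluminium adduct is stable at -78 °C, so C4 is not epimerised.

### Assembly and endgame

Step 23
Reactants: 27 C19 phosphonopropanoate; 35 fragment C
Product: 37 open-chain (2Z)-enoate carrying the C7 vinyl iodide and the C8 terminal alkyne (4S,5R,11R,14R,15S,17R,18R,19R), via potassium phosphonate carbanion 36 (not isolated)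
Conditions: KHMDS, 18-crown-6, THF, -78 °C; then 35, -78 °C
Reagents that add atoms: none
Why: In the Still–Gennari olefination the electron-poor bis(trifluoroethyl) phosphonate with a dissociated potassium ion eliminates under kinetic control and gives the trisubstituted 2Z-enoate without epimerising C4.

Step 24
Reactants: 37 open-chain iodide–alkyne
Product: 38 macrocyclic (2Z,6E,12Z)-6-en-8-yne lactone with 5-OTES and 11-OTBS (4S,5R,11R,14R,15S,17R,18R,19R)
Conditions: Pd(PPh3)4 (10 mol %), copper iodide (CuI, 20 mol %), Et3N, degassed THF (1 mM, slow addition), rt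
Reagents that add atoms: none
Why: In the Sonogashira macrocyclisation, oxidative addition of zerovalent palladium into the C7–I bond is far faster at rt than ionisation of the secondary dienyl ester, and high dilution favours closure of the C7–C8 bond with retention of 6E.

Step 25
Reactants: 38 macrocyclic enyne
Product: 39 (2Z,6E,8Z,12Z)-macrolactone with 5-OTES and 11-OTBS
Conditions: zinc dust activated with Cu(OAc)2 and AgNO3, MeOH–H2O, rt to 35 °C
Reagents that add atoms: none
Why: The Boland reduction adds two hydrogens syn only to the conjugated alkyne, which sets 8Z and leaves alkenes, esters and silyl ethers alone.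

Step 26
Reactants: 39 bis-silyl macrolactone
Product: 40 C5 alcohol of the macrolactone (11-OTBS kept)
Conditions: PPTS (cat.), MeOH–CH2Cl2, 0 °C
Reagents that add atoms: none
Why: Mild acid-catalysed methanolysis removes the TES ether much faster than the bulkier TBS ether.

Step 27
Reactants: 40 C5 alcohol
Product: 41 C5 ketone (6E,8Z-dienone) with 11-OTBS
Conditions: DMP, NaHCO3, CH2Cl2, 0 °C
Reagents that add atoms: none
Why: Buffered Dess–Martin oxidation is neutral and fast, so the now acidic C4 centre (α to the ketone, γ to the enoate) keeps its S configuration.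

Step 28
Reactants: 41 C5 ketone with 11-OTBS
Product: 42 22,23-deoxy precursor of the target (free C11-OH and penta-1,3-dienyl side chain)
Conditions: HF·pyridine, excess pyridine, THF, 0 °C to rt
Reagents that add atoms: none
Why: Buffered fluoride desilylation is done before the acid-labile vinyl oxirane exists and is too weakly basic to epimerise C4.

Step 29
Reactants: 42 22,23-deoxy precursor
Product: 43 target CNP0117824.1
Conditions: D-fructose-derived Shi ketone (1 equiv), Oxone (2KHSO5·KHSO4·K2SO4), NaHCO3, aq Na2EDTA, MeCN–dimethoxymethane, 0 °C, pH 7–8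
Reagents that add atoms: potassium peroxymonosulfate [K+].OOS(=O)(=O)[O-]
Why: In the Shi epoxidation the chiral dioxirane attacks the most electron-rich alkene, the distal E-C22=C23 (the others are deactivated by carbonyl conjugation, the allylic acyloxy group, or two allylic oxygens with Z-hindrance), and the spiro transition state of the D-fructose ketone gives the (22R,23R)-trans-oxirane.

## Compound list
1 | prop-2-yn-1-ol | C#CCO | starting material
2 | bromomagnesium (Z)-3-(bromomagnesio)-2-methylprop-2-en-1-olate | Br[Mg]OC/C(C)=C\[Mg]Br | intermediate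
3 | (Z)-3-iodo-2-methylprop-2-en-1-ol | OC/C(C)=C\I | intermediate
4 | (Z)-3-iodo-2-methylprop-2-enal | O=C/C(C)=C\I | intermediate
5 | allenylboronic acid pinacol ester | C=C=CB1OC(C)(C)C(C)(C)O1 | starting material
6 | (1Z,3R)-1-iodo-2-methylhex-1-en-5-yn-3-ol (C11 R) | I/C=C(/C)[C@H](O)CC#C | intermediate
7 | fragment B, TBS ether of 6 | I/C=C(/C)[C@H](O[Si](C)(C)C(C)(C)C)CC#C | intermediate
8 | (3S)-3-hydroxyoxolan-2-one, (S)-α-hydroxy-γ-butyrolactone | O[C@H]1CCOC1=O | starting material
9 | (3S)-3-methoxyoxolan-2-one | CO[C@H]1CCOC1=O | intermediate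
10 | (2S)-4-hydroxy-N,2-dimethoxy-N-methylbutanamide | CO[C@@H](CCO)C(=O)N(C)OC | intermediate
11 | (2S)-N,2-dimethoxy-N-methyl-4-oxobutanamide | CO[C@@H](CC=O)C(=O)N(C)OC | intermediate
12 | cis-but-2-ene | C/C=C\C | starting material
13 | (Z)-crotylpotassium | C/C=C\[CH2-].[K+] | intermediate
14 | (Z)-crotyldiisopinocampheylborane, Ipc groups from (-)-α-pinene | C/C=C\CB([C@H]1C[C@H]2C[C@@H]([C@@H]1C)C2(C)C)[C@H]1C[C@H]2C[C@@H]([C@@H]1C)C2(C)C | intermediate
15 | (2S,4S,5S)-4-hydroxy-N,2-dimethoxy-N,5-dimethylhept-6-enamide (15S,17S,18S) | CO[C@@H](C[C@H](O)[C@@H](C)C=C)C(=O)N(C)OC | intermediate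
16 | (2S,4S,5S)-N,2-dimethoxy-N,5-dimethyl-4-(methylsulfonyloxy)hept-6-enamide | CO[C@@H](C[C@H](OS(C)(=O)=O)[C@@H](C)C=C)C(=O)N(C)OC | intermediate
17 | fragment A, (3S,4S,6S)-6-methoxy-3-methyl-7-oxohept-1-en-4-yl methanesulfonate | CO[C@@H](C[C@H](OS(C)(=O)=O)[C@@H](C)C=C)C=O | intermediate
18 | open-chain C8–C20 hydroxy mesylate (11R,14R,15S,17S,18S; 12Z) | CO[C@H]([C@H](O)/C=C(/C)[C@H](O[Si](C)(C)C(C)(C)C)CC#C)C[C@H](OS(C)(=O)=O)[C@@H](C)C=C | intermediate
19 | 2,5-cis-oxolane with but-3-en-2-yl group (11R,14R,15S,17R,18S) | CO[C@H]1C[C@H]([C@@H](C)C=C)O[C@@H]1/C=C(/C)[C@H](O[Si](C)(C)C(C)(C)C)CC#C | intermediate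
20 | 19,20-diol of 19 (epimers at C19) | CO[C@H]1C[C@H]([C@@H](C)C(O)CO)O[C@@H]1/C=C(/C)[C@H](O[Si](C)(C)C(C)(C)C)CC#C | intermediate
21 | C19 aldehyde (11R,14R,15S,17R,18R) | CO[C@H]1C[C@H]([C@@H](C)C=O)O[C@@H]1/C=C(/C)[C@H](O[Si](C)(C)C(C)(C)C)CC#C | intermediate
22 | (E)-but-2-enal, crotonaldehyde | C/C=C/C=O | starting material
23 | (1E,3E)-1-iodopenta-1,3-diene | I/C=C/C=C/C | intermediate
24 | C8–C24 dienyl alcohol (11R,14R,15S,17R,18S,19R) | CO[C@H]1C[C@H]([C@@H](C)[C@H](O)/C=C/C=C/C)O[C@@H]1/C=C(/C)[C@H](O[Si](C)(C)C(C)(C)C)CC#C | intermediate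
25 | ethyl 2-[bis(2,2,2-trifluoroethoxy)phosphoryl]propanoate | CCOC(=O)C(C)P(=O)(OCC(F)(F)F)OCC(F)(F)F | starting material
26 | 2-[bis(2,2,2-trifluoroethoxy)phosphoryl]propanoic acid | OC(=O)C(C)P(=O)(OCC(F)(F)F)OCC(F)(F)F | intermediate
27 | C19 phosphonopropanoate of 24 | CO[C@H]1C[C@H]([C@@H](C)[C@H](OC(=O)C(C)P(=O)(OCC(F)(F)F)OCC(F)(F)F)/C=C/C=C/C)O[C@@H]1/C=C(/C)[C@H](O[Si](C)(C)C(C)(C)C)CC#C | intermediate
28 | dimethylaluminium (E)-3-(dimethylalumanyl)-2-methylprop-2-en-1-olate | C[Al](C)OC/C(C)=C/[Al](C)C | intermediate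
29 | (E)-3-iodo-2-methylprop-2-en-1-ol | OC/C(C)=C/I | intermediate
30 | (E)-3-iodo-2-methylprop-2-enal | O=C/C(C)=C/I | intermediate
31 | (4S)-4-benzyl-3-propanoyl-1,3-thiazolidine-2-thione | CCC(=O)N1[C@@H](Cc2ccccc2)CSC1=S | starting material
32 | trichlorotitanium (Z)-enolate of 31 | C/C=C(\O[Ti](Cl)(Cl)Cl)N1[C@@H](Cc2ccccc2)CSC1=S | intermediate
33 | non-Evans syn aldol adduct (C4 R, C5 R in this compound) | O=C([C@H](C)[C@@H](O)/C(C)=C/I)N1[C@@H](Cc2ccccc2)CSC1=S | intermediate
34 | C5 TES ether of 33 | O=C([C@H](C)[C@@H](O[Si](CC)(CC)CC)/C(C)=C/I)N1[C@@H](Cc2ccccc2)CSC1=S | intermediate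
35 | fragment C, (2R,3R,4E)-5-iodo-2,4-dimethyl-3-(triethylsilyloxy)pent-4-enal | O=C[C@H](C)[C@@H](O[Si](CC)(CC)CC)/C(C)=C/I | intermediate
36 | potassium salt of the phosphonate carbanion of 27 | [K+].CO[C@H]1C[C@H]([C@@H](C)[C@H](OC(=O)[C-](C)P(=O)(OCC(F)(F)F)OCC(F)(F)F)/C=C/C=C/C)O[C@@H]1/C=C(/C)[C@H](O[Si](C)(C)C(C)(C)C)CC#C | intermediate
37 | open-chain (2Z)-enoate with C7 vinyl iodide and C8 alkyne (4S,5R,11R,14R,15S,17R,18R,19R) | CO[C@H]1C[C@H]([C@@H](C)[C@H](OC(=O)/C(C)=C\[C@H](C)[C@@H](O[Si](CC)(CC)CC)/C(C)=C/I)/C=C/C=C/C)O[C@@H]1/C=C(/C)[C@H](O[Si](C)(C)C(C)(C)C)CC#C | intermediate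
38 | macrocyclic 6-en-8-yne lactone, 5-OTES, 11-OTBS | CO[C@H]1C[C@H]2O[C@@H]1/C=C(/C)[C@H](O[Si](C)(C)C(C)(C)C)CC#C/C=C(\C)[C@H](O[Si](CC)(CC)CC)[C@@H](C)/C=C(/C)C(=O)O[C@H](/C=C/C=C/C)[C@@H]2C | intermediate
39 | (2Z,6E,8Z,12Z)-macrolactone, 5-OTES, 11-OTBS | CO[C@H]1C[C@H]2O[C@@H]1/C=C(/C)[C@H](O[Si](C)(C)C(C)(C)C)C/C=C\C=C(/C)[C@H](O[Si](CC)(CC)CC)[C@@H](C)/C=C(/C)C(=O)O[C@H](/C=C/C=C/C)[C@@H]2C | intermediate
40 | macrolactone C5 alcohol, 11-OTBS (4S,5R) | CO[C@H]1C[C@H]2O[C@@H]1/C=C(/C)[C@H](O[Si](C)(C)C(C)(C)C)C/C=C\C=C(/C)[C@H](O)[C@@H](C)/C=C(/C)C(=O)O[C@H](/C=C/C=C/C)[C@@H]2C | intermediate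
41 | macrolactone C5 ketone, 11-OTBS (4S) | CO[C@H]1C[C@H]2O[C@@H]1/C=C(/C)[C@H](O[Si](C)(C)C(C)(C)C)C/C=C\C=C(/C)C(=O)[C@@H](C)/C=C(/C)C(=O)O[C@H](/C=C/C=C/C)[C@@H]2C | intermediate
42 | 22,23-deoxy precursor (4S,11R,14R,15S,17R,18R,19R) | CO[C@H]1C[C@H]2O[C@@H]1/C=C(/C)[C@H](O)C/C=C\C=C(/C)C(=O)[C@@H](C)/C=C(/C)C(=O)O[C@H](/C=C/C=C/C)[C@@H]2C | intermediate
43 | CNP0117824.1 (4S,11R,14R,15S,17R,18R,19R,22R,23R; 2Z,6E,8Z,12Z,20E) | CO[C@H]1C[C@H]2O[C@@H]1/C=C(/C)[C@H](O)C/C=C\C=C(/C)C(=O)[C@@H](C)/C=C(/C)C(=O)O[C@H](/C=C/[C@H]1O[C@@H]1C)[C@@H]2C | target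

## Step count and risks
Total step count: 29.
Longest linear sequence: 18 steps from 8 to 43 (steps 5–13, 15, 17, 23–29).

**Step 11 (facial selectivity of the first Nozaki–Hiyama–Kishi coupling).** The fallback sets out from 18, taken as a C14 epimer mixture, and comes back at 18. C14 is then set by hydride delivery instead of by the C–C bond formation. Dess–Martin oxidation of the mixture gives the (Z)-α-methoxy enone F1. Zn(BH4)2 in Et2O at -78 °C reduces it through the five-membered Cram chelate between the C14 carbonyl and the C15 methoxy group. Hydride therefore enters from the side of the C15 hydrogen and gives the 14,15-anti alcohol 18.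

**Step 24 (macrocyclic Sonogashira beside a dienyl ester).** The fallback sets out from 24, 25 and 35 and comes back at 39. The ring is closed at the ester bond instead of at C7–C8.
- Still–Gennari olefination of 35 with 25 gives the ethyl (2Z)-dienoate vinyl iodide F2.
- Intermolecular Sonogashira coupling of F2 with the free alcohol 24 gives the open-chain enyne hydroxy ester F3. A free dienyl alcohol is not ionised by zerovalent palladium.
- Reduction with copper- and silver-activated zinc gives the open-chain (6E,8Z)-diene hydroxy ester F4.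
- Me3SnOH in 1,2-dichloroethane gives the seco acid F5.
- Shiina macrolactonisation (2-methyl-6-nitrobenzoic anhydride, DMAP, high dilution) gives 39.

**Step 29 (site selectivity, alcohol oxidation and C4 integrity in the last-step epoxidation).** The fallback sets out from 41 and comes back at 43. The epoxidation is moved in front of the last deprotection. The bulky C11 silyl ether then shields C12=C13, and no free allylic alcohol meets the dioxirane. Shi epoxidation of 41 gives the 11-O-TBS ether of the target F6. Neutral fluoride (TASF, wet DMF, 0 °C) then frees C11-OH without opening the vinyl oxirane and gives 43.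

## Further compounds
F1 | step 11 | (3S,4S,6S,8Z,10R)-10-(tert-butyldimethylsilyloxy)-6-methoxy-3,9-dimethyl-7-oxotrideca-1,8-dien-12-yn-4-yl methanesulfonate | CO[C@H](C(=O)/C=C(/C)[C@H](O[Si](C)(C)C(C)(C)C)CC#C)C[C@H](OS(C)(=O)=O)[C@@H](C)C=C
F2 | step 24 | ethyl (2Z,4S,5R,6E)-7-iodo-2,4,6-trimethyl-5-(triethylsilyloxy)hepta-2,6-dienoate | CCOC(=O)/C(C)=C\[C@H](C)[C@@H](O[Si](CC)(CC)CC)/C(C)=C/I
F3 | step 24 | open-chain C1–C24 6-en-8-yne hydroxy ethyl ester | CO[C@H]1C[C@H]([C@@H](C)[C@H](O)/C=C/C=C/C)O[C@@H]1/C=C(/C)[C@H](O[Si](C)(C)C(C)(C)C)CC#C/C=C(\C)[C@H](O[Si](CC)(CC)CC)[C@@H](C)/C=C(/C)C(=O)OCC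
F4 | step 24 | open-chain C1–C24 (6E,8Z)-diene hydroxy ethyl ester | CO[C@H]1C[C@H]([C@@H](C)[C@H](O)/C=C/C=C/C)O[C@@H]1/C=C(/C)[C@H](O[Si](C)(C)C(C)(C)C)C/C=C\C=C(/C)[C@H](O[Si](CC)(CC)CC)[C@@H](C)/C=C(/C)C(=O)OCC
F5 | step 24 | seco acid (C1 acid, C19 alcohol) | CO[C@H]1C[C@H]([C@@H](C)[C@H](O)/C=C/C=C/C)O[C@@H]1/C=C(/C)[C@H](O[Si](C)(C)C(C)(C)C)C/C=C\C=C(/C)[C@H](O[Si](CC)(CC)CC)[C@@H](C)/C=C(/C)C(=O)O
F6 | step 29 | 11-O-TBS ether of the target | CO[C@H]1C[C@H]2O[C@@H]1/C=C(/C)[C@H](O[Si](C)(C)C(C)(C)C)C/C=C\C=C(/C)C(=O)[C@@H](C)/C=C(/C)C(=O)O[C@H](/C=C/[C@H]1O[C@@H]1C)[C@@H]2C
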